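**Plan**

1. Numbering: dihydrobenzofuran O1, C2, C3, C3a, C4 (OMe), C5 (enone), C7a. Ring A is the benzene ring of the benzofuran, ring B the dihydrofuran, ring C the 4-hydroxyphenyl group.
2. Retrosynthetic cuts, in order: the enone Cα=Cβ bond (aldol condensation, ring C leaves as its methyl ketone); the C3–C3a bond of ring B; the two carbinol C–CH3 bonds (back to an ester); the O1–C2 aryl ether bond (back to a lactate); the C5–CHO bond.
3. Enabling feature: with C3–C3a cut, C3 is simply the methyl group of a lactic acid unit on O1. It lies 1,5 to C3a through O1–C2, so palladium on C3a reaches a C3–H bond through a six-membered palladacycle. C3a is the carbon between the two ring A oxygens (O1 and the C4 methoxy), so symmetrical 2-bromoresorcinol places the halogen there with no regiochemical question.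
4. Forward: ring A is bought; formyl group, lactate side chain, methyl ether, acetal, carbinol methyls and a silyl cap are added; ring B is closed by C(sp3)–H arylation; deprotection and condensation then bring in the enone and ring C.
5. Stereochemistry: C2 (S) comes from methyl (R)-lactate through one inversion in the Mitsunobu etherification and is not touched again; the E alkene is the thermodynamic outcome of the condensation.

Key step: step 7

Assumption: the three numbered starting materials are taken as commercial.

**Route**

Step 1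
Reactants: 1 2-bromoresorcinol (2-bromobenzene-1,3-diol)
Product: 3 3-bromo-2,4-dihydroxybenzaldehyde, via iminium chloride 2 (not isolated)
Conditions: POCl3, DMF, MeCN, −15 °C to rt; then H2O, 50 °C
Reagents that add atoms: N,N-dimethylformamide CN(C)C=O; water O
Why: Vilsmeier–Haack formylation, in which the chloroiminium ion attacks the position para to one hydroxyl and ortho to the other (C4 and C6 of the symmetrical diol are equivalent), so a single aldehyde is expected after hydrolysis of the iminium salt and no stereocenter is formed.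

Step 2
Reactants: 3 3-bromo-2,4-dihydroxybenzaldehyde; 4 methyl (R)-lactate (methyl (2R)-2-hydroxypropanoate)
Product: 6 methyl (2S)-2-(2-bromo-4-formyl-3-hydroxyphenoxy)propanoate, via alkoxyphosphonium phenoxide 5 (not isolated)
Conditions: PPh3, DIAD, THF, 0 °C to rt
Reagents that add atoms: none
Why: Mitsunobu etherification, in which the 4-OH (para to the aldehyde, more acidic, not hydrogen-bonded) should react while the 2-OH stays chelated to the aldehyde, and SN2 displacement of the alkoxyphosphonium group inverts the lactate carbon from R to S, which sets C2 of the target.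

Step 3
Reactants: 6 methyl (2S)-2-(2-bromo-4-formyl-3-hydroxyphenoxy)propanoate
Product: 7 methyl (2S)-2-(2-bromo-4-formyl-3-methoxyphenoxy)propanoate
Conditions: MeI, K2CO3, DMF, rt
Reagents that add atoms: iodomethane CI
Why: Williamson O-methylation of the remaining chelated phenol with a mild carbonate base at room temperature, under which the α-aryloxy ester stereocenter is not expected to epimerize.

Step 4
Reactants: 7 methyl (2S)-2-(2-bromo-4-formyl-3-methoxyphenoxy)propanoate
Product: 8 methyl (2S)-2-[2-bromo-4-(1,3-dioxolan-2-yl)-3-methoxyphenoxy]propanoate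
Conditions: (TMSOCH2)2, TMSOTf (cat.), CH2Cl2, −78 to −20 °C; then pyridine
Reagents that add atoms: 1,2-bis(trimethylsilyloxy)ethane C[Si](C)(C)OCCO[Si](C)(C)C
Why: Acid-catalysed acetalization with the bis-silyl ether of ethylene glycol under aprotic conditions masks the aldehyde as a 1,3-dioxolane without touching the ester or the stereocenter, so that the Grignard reagent of the next step meets only the ester.

Step 5
Reactants: 8 methyl (2S)-2-[2-bromo-4-(1,3-dioxolan-2-yl)-3-methoxyphenoxy]propanoate
Product: 10 (3S)-3-[2-bromo-4-(1,3-dioxolan-2-yl)-3-methoxyphenoxy]-2-methylbutan-2-ol, via methyl ketone 9 (not isolated)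
Conditions: MeMgBr (3 equiv), THF, 0 °C to rt; then NH4Cl (aq)
Reagents that add atoms: methylmagnesium bromide C[Mg]Br
Why: Double Grignard addition to the ester through the chelated α-aryloxy methyl ketone, which should add the second equivalent faster than it enolizes, builds the tertiary carbinol with the C2 configuration intact, while acetal and aryl bromide are inert to MeMgBr at this temperature.

Step 6
Reactants: 10 (3S)-3-[2-bromo-4-(1,3-dioxolan-2-yl)-3-methoxyphenoxy]-2-methylbutan-2-ol
Product: 11 {[(3S)-3-[2-bromo-4-(1,3-dioxolan-2-yl)-3-methoxyphenoxy]-2-methylbutan-2-yl]oxy}(trimethyl)silane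
Conditions: TMSCl, imidazole, DMF, rt
Reagents that add atoms: chlorotrimethylsilane C[Si](C)(C)Cl
Why: Silylation of the tertiary alcohol as its trimethylsilyl ether removes the free hydroxyl that could otherwise engage the arylpalladium intermediate of the next step in C–O bond formation to a 1,4-benzodioxane.

Step 7
Reactants: 11 {[(3S)-3-[2-bromo-4-(1,3-dioxolan-2-yl)-3-methoxyphenoxy]-2-methylbutan-2-yl]oxy}(trimethyl)silane
Product: 14 ({2-[(2S)-5-(1,3-dioxolan-2-yl)-4-methoxy-2,3-dihydro-1-benzofuran-2-yl]propan-2-yl}oxy)(trimethyl)silane, via arylpalladium pivalate 12 (not isolated), via palladacycle 13 (not isolated)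
Conditions: Pd(OAc)2 (5 mol%), PCy3·HBF4 (10 mol%), PivOH (30 mol%), Cs2CO3 (1.5 equiv), mesitylene, 135 °C
Reagents that add atoms: none
Why: Zerovalent palladium (from Pd(OAc)2 and PCy3) inserts into the C–Br bond between the two ring A oxygens, bromide is exchanged for pivalate, and the pivalate takes a proton from the lactate-derived methyl group by concerted metalation–deprotonation to give a six-membered palladacycle, whose C(sp2)–C(sp3) reductive elimination forms the C3–C3a bond and returns zerovalent palladium. The closest known reaction type is the palladium/pivalate-catalysed intramolecular C(sp3)–H arylation of 2-bromophenyl alkyl ethers to 2,3-dihydrobenzofurans and of N-sec-alkyl-2-bromoanilines to 2-substituted indolines. Ring B closes as a five-membered ring by contraction of the six-membered palladacycle, an exo-type closure at the primary methyl carbon. No stereocenter is created: C2 is carried over from the lactate, no bond to it is made or broken, and metalation of the neighbouring methyl group cannot epimerize it. The step needs site selectivity among the C–H bonds and chemoselectivity against C–O coupling: the C2 methyl group is the only primary C–H that reaches palladium through a six-membered palladacycle (the carbinol methyl groups would need a seven-membered one, while the OMe group and the C2–H would give five-membered ones that could only close a strained four-membered ring), the position on ring A is fixed by the bromine, and the tertiary hydroxyl is capped as its silyl ether.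

Step 8
Reactants: 14 ({2-[(2S)-5-(1,3-dioxolan-2-yl)-4-methoxy-2,3-dihydro-1-benzofuran-2-yl]propan-2-yl}oxy)(trimethyl)silane
Product: 15 (2S)-2-(2-hydroxypropan-2-yl)-4-methoxy-2,3-dihydro-1-benzofuran-5-carbaldehyde
Conditions: 1 M HCl (aq), THF, rt
Reagents that add atoms: water O
Why: Dilute aqueous acid should hydrolyse the electron-rich aryl dioxolane and the trimethylsilyl ether in one operation (acetal hydrolysis plus desilylation), while the tertiary alcohol, deactivated towards ionization by the neighbouring ether oxygen, and the C2 stereocenter should be untouched.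

Step 9
Reactants: 15 (2S)-2-(2-hydroxypropan-2-yl)-4-methoxy-2,3-dihydro-1-benzofuran-5-carbaldehyde; 16 4-hydroxyacetophenone (1-(4-hydroxyphenyl)ethan-1-one)
Product: 18 (2E)-1-(4-hydroxyphenyl)-3-[(2S)-2-(2-hydroxypropan-2-yl)-4-methoxy-2,3-dihydro-1-benzofuran-5-yl]prop-2-en-1-one, via aldol adduct 17 (not isolated)
Conditions: KOH (50% aq), EtOH, rt; then 1 M HCl to pH 5
Reagents that add atoms: none
Why: Claisen–Schmidt (crossed aldol) condensation, in which the ketone enolate formed in excess KOH adds to the non-enolizable aldehyde and the aldol adduct loses water by E1cB to the conjugated enone, expected as the thermodynamically favoured E isomer, while C2 bears no acidic hydrogen and is unaffected.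

**Compound list**

1 | 2-bromoresorcinol (2-bromobenzene-1,3-diol) | Oc1cccc(O)c1Br | starting material
2 | (3-bromo-2,4-dihydroxybenzylidene)dimethylammonium chloride | C[N+](C)=Cc1ccc(O)c(Br)c1O.[Cl-] | intermediate (not isolated)
3 | 3-bromo-2,4-dihydroxybenzaldehyde | O=Cc1ccc(O)c(Br)c1O | intermediate
4 | methyl (R)-lactate (methyl (2R)-2-hydroxypropanoate) | C[C@@H](O)C(=O)OC | starting material
5 | methyl (2R)-2-[(triphenylphosphonio)oxy]propanoate 2-bromo-4-formyl-3-hydroxyphenolate (ion pair) | C[C@@H](O[P+](c1ccccc1)(c1ccccc1)c1ccccc1)C(=O)OC.[O-]c1ccc(C=O)c(O)c1Br | intermediate (not isolated)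
6 | methyl (2S)-2-(2-bromo-4-formyl-3-hydroxyphenoxy)propanoate | C[C@H](Oc1ccc(C=O)c(O)c1Br)C(=O)OC | intermediate
7 | methyl (2S)-2-(2-bromo-4-formyl-3-methoxyphenoxy)propanoate | C[C@H](Oc1ccc(C=O)c(OC)c1Br)C(=O)OC | intermediate
8 | methyl (2S)-2-[2-bromo-4-(1,3-dioxolan-2-yl)-3-methoxyphenoxy]propanoate | C[C@H](Oc1ccc(C2OCCO2)c(OC)c1Br)C(=O)OC | intermediate
9 | (3S)-3-[2-bromo-4-(1,3-dioxolan-2-yl)-3-methoxyphenoxy]butan-2-one | C[C@H](Oc1ccc(C2OCCO2)c(OC)c1Br)C(C)=O | intermediate (not isolated)
10 | (3S)-3-[2-bromo-4-(1,3-dioxolan-2-yl)-3-methoxyphenoxy]-2-methylbutan-2-ol | C[C@H](Oc1ccc(C2OCCO2)c(OC)c1Br)C(C)(C)O | intermediate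
11 | {[(3S)-3-[2-bromo-4-(1,3-dioxolan-2-yl)-3-methoxyphenoxy]-2-methylbutan-2-yl]oxy}(trimethyl)silane | C[C@H](Oc1ccc(C2OCCO2)c(OC)c1Br)C(C)(C)O[Si](C)(C)C | intermediate
12 | arylpalladium pivalate: 11 with Br replaced by Pd(OPiv)(PCy3), divalent palladium on the ring A carbon between the two oxygens | C[C@H](Oc1ccc(C2OCCO2)c(OC)c1[Pd-](OC(=O)C(C)(C)C)[P+](C3CCCCC3)(C3CCCCC3)C3CCCCC3)C(C)(C)O[Si](C)(C)C | intermediate (not isolated)
13 | six-membered palladacycle: Pd(PCy3), divalent palladium, bonded to the future C3a of ring A and to the former C2 methyl carbon (future C3); C2 is R | [Pd-]1([P+](C3CCCCC3)(C3CCCCC3)C3CCCCC3)C[C@@H](C(C)(C)O[Si](C)(C)C)Oc2ccc(C4OCCO4)c(OC)c12 | intermediate (not isolated)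
14 | ({2-[(2S)-5-(1,3-dioxolan-2-yl)-4-methoxy-2,3-dihydro-1-benzofuran-2-yl]propan-2-yl}oxy)(trimethyl)silane | COc1c(C2OCCO2)ccc2c1C[C@@H](C(C)(C)O[Si](C)(C)C)O2 | intermediate
15 | (2S)-2-(2-hydroxypropan-2-yl)-4-methoxy-2,3-dihydro-1-benzofuran-5-carbaldehyde | COc1c(C=O)ccc2c1C[C@@H](C(C)(C)O)O2 | intermediate
16 | 4-hydroxyacetophenone (1-(4-hydroxyphenyl)ethan-1-one) | CC(=O)c1ccc(O)cc1 | starting material
17 | 3-hydroxy-1-(4-hydroxyphenyl)-3-[(2S)-2-(2-hydroxypropan-2-yl)-4-methoxy-2,3-dihydro-1-benzofuran-5-yl]propan-1-one (both epimers at the new carbinol carbon) | COc1c(C(O)CC(=O)c2ccc(O)cc2)ccc2c1C[C@@H](C(C)(C)O)O2 | intermediate (not isolated)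
18 | (2E)-1-(4-hydroxyphenyl)-3-[(2S)-2-(2-hydroxypropan-2-yl)-4-methoxy-2,3-dihydro-1-benzofuran-5-yl]prop-2-en-1-one | COc1c(/C=C/C(=O)c2ccc(O)cc2)ccc2c1C[C@@H](C(C)(C)O)O2 | target

**Summary**

Total step count: 9. Longest linear sequence: 9 steps (1 to 18); 4 and 16 enter as purchased partners.

Steps most likely to fail:

Step 7. Oxidative addition at the bromide flanked by two alkoxy groups may be slow, so that protodebromination, metalation at a wrong C–H bond, or loss of the silyl cap followed by C–O ring closure could compete with the desired palladacycle. The fallback closes ring B at O1–C2 instead, by known chemistry; it sets out from 3 and returns at 15. Compound 3 is silylated at the free 4-OH (TIPSCl, imidazole, CH2Cl2) to 3-bromo-2-hydroxy-4-(triisopropylsilyloxy)benzaldehyde F1. This is methylated (MeI, Ag2O, MeCN) to 3-bromo-2-methoxy-4-(triisopropylsilyloxy)benzaldehyde F2. Stille coupling at the bromide (tributyl(3-methylbut-2-en-1-yl)stannane, Pd(PPh3)4, DMF, 90 °C) should give 2-methoxy-3-(3-methylbut-2-en-1-yl)-4-(triisopropylsilyloxy)benzaldehyde F3. Shi epoxidation (D-fructose-derived ketone catalyst, KHSO5, K2CO3, MeCN/dimethoxymethane/H2O, 0 °C) should give 3-{[(2R)-3,3-dimethyloxiran-2-yl]methyl}-2-methoxy-4-(triisopropylsilyloxy)benzaldehyde F4, the R epoxide being the one expected from the spiro transition-state model. TBAF in THF then frees the phenoxide, which should open the epoxide 5-exo at its secondary carbon with inversion to give 15 with S configuration at C2. The route continues with step 9.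

Step 9. The ketone is deprotonated first at its phenol, so enolate formation is slow, and the aldehyde is electron-rich and ortho-disubstituted; the condensation may stall or be overtaken by base-induced side reactions on long exposure. The fallback replaces the aldol condensation by a Wittig olefination under neutral conditions; it sets out from 16 and 15 and returns at 18. Compound 16 is brominated at the methyl group (CuBr2, EtOAc/CHCl3, reflux) to 2-bromo-1-(4-hydroxyphenyl)ethan-1-one F5. This is quaternized (PPh3, MeCN, rt) to [2-(4-hydroxyphenyl)-2-oxoethyl]triphenylphosphonium bromide F6. Aqueous Na2CO3/CH2Cl2 converts it to the stabilized ylide 1-(4-hydroxyphenyl)-2-(triphenyl-λ5-phosphanylidene)ethan-1-one F7. Heating F7 with 15 in toluene at 100 °C should give the E enone 18.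

Step 2. Discrimination between the two phenolic hydroxyls may be poor, or displacement by the phenol next to bromine may be slow, so that elimination of the activated lactate wins. The fallback replaces the redox condensation by alkylation with a preformed sulfonate; it sets out from 4 and 3 and returns at 6. Compound 4 is tosylated with retention (TsCl, Et3N, DMAP cat., CH2Cl2, 0 °C) to methyl (2R)-2-{[(4-methylphenyl)sulfonyl]oxy}propanoate F8. Compound 3 is then alkylated with F8 at the more acidic 4-OH (K2CO3, 1 equiv, MeCN, 60 °C) by SN2 with inversion, which should give 6.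

**Further compounds**

F1 | step 7 | 3-bromo-2-hydroxy-4-(triisopropylsilyloxy)benzaldehyde | O=Cc1ccc(O[Si](C(C)C)(C(C)C)C(C)C)c(Br)c1O
F2 | step 7 | 3-bromo-2-methoxy-4-(triisopropylsilyloxy)benzaldehyde | COc1c(C=O)ccc(O[Si](C(C)C)(C(C)C)C(C)C)c1Br
F3 | step 7 | 2-methoxy-3-(3-methylbut-2-en-1-yl)-4-(triisopropylsilyloxy)benzaldehyde | COc1c(C=O)ccc(O[Si](C(C)C)(C(C)C)C(C)C)c1CC=C(C)C
F4 | step 7 | 3-{[(2R)-3,3-dimethyloxiran-2-yl]methyl}-2-methoxy-4-(triisopropylsilyloxy)benzaldehyde | COc1c(C=O)ccc(O[Si](C(C)C)(C(C)C)C(C)C)c1C[C@H]1OC1(C)C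
F5 | step 9 | 2-bromo-1-(4-hydroxyphenyl)ethan-1-one | O=C(CBr)c1ccc(O)cc1
F6 | step 9 | [2-(4-hydroxyphenyl)-2-oxoethyl]triphenylphosphonium bromide | O=C(C[P+](c1ccccc1)(c1ccccc1)c1ccccc1)c1ccc(O)cc1.[Br-]
F7 | step 9 | 1-(4-hydroxyphenyl)-2-(triphenyl-λ5-phosphanylidene)ethan-1-one | O=C(C=P(c1ccccc1)(c1ccccc1)c1ccccc1)c1ccc(O)cc1
F8 | step 2 | methyl (2R)-2-{[(4-methylphenyl)sulfonyl]oxy}propanoate | C[C@@H](OS(=O)(=O)c1ccc(C)cc1)C(=O)OC
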